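**Retrosynthetic overview**
1. The ester C–O bond is made last, by lipase-selective palmitoylation of the primary benzylic OH of triol 9 with both phenols left free.
2. Ring A has hidden symmetry (OMe para to the ether oxygen), so its CH2OH and OH both come from the two equivalent C–Br bonds of dibromide 6 (one Br/Li exchange with CH2O, then hydroxylation of the other).
3. Key step: no aryl–O cross-coupling. The diaryl ether oxygen is installed by phenoxide addition–elimination on a β-chloroenone, and ring B is then created as an arene by palladium-catalysed aerobic dehydrogenation.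
4. Ring order: ring A is aromatic from the start (4-methoxyphenol); ring B is carried as a cyclohexenone from 5-methylcyclohexane-1,3-dione and aromatized in step 4.

Assumption: the target has no stereocentre, so there is no enantiomer to select; the only stereocentre in the route (C5 of the cyclohexenone in 4 and 5, racemic) is erased on aromatization.

**Step 1**
Reactants: 1 4-methoxyphenol
Product: 2 2,6-dibromo-4-methoxyphenol
Conditions: Br2 (2.05 equiv), CH2Cl2, 0 °C → rt
Reagents that add atoms: bromine (BrBr)
Why: Electrophilic aromatic bromination in which the free OH is the stronger director and its para position is blocked, so both bromines enter ortho to OH.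

**Step 2**
Reactants: 3 5-methylcyclohexane-1,3-dione
Product: 4 3-chloro-5-methylcyclohex-2-en-1-one (racemic)
Conditions: (COCl)2 (1.2 equiv), DMF (cat.), CH2Cl2, 0 °C → rt
Reagents that add atoms: oxalyl chloride (O=C(Cl)C(=O)Cl)
Why: Vilsmeier-type conversion of a vinylogous acid into the vinylogous acid chloride; the dione is symmetric, so only one constitutional isomer forms, and the C5 centre is racemic and irrelevant.

**Step 3**
Reactants: 2 2,6-dibromo-4-methoxyphenol; 4 3-chloro-5-methylcyclohex-2-en-1-one
Product: 5 3-(2,6-dibromo-4-methoxyphenoxy)-5-methylcyclohex-2-en-1-one (racemic)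
Conditions: K2CO3 (1.5 equiv), DMF, 60 °C
Reagents that add atoms: none
Why: Nucleophilic vinylic substitution (conjugate addition–elimination) of the phenoxide on the β-chloroenone forms the future diaryl ether C–O bond without a metal, and hindered 2,6-dihalophenoxides are still competent O-nucleophiles toward such activated vinyl chlorides.

**Step 4**
Reactants: 5 3-(2,6-dibromo-4-methoxyphenoxy)-5-methylcyclohex-2-en-1-one
Product: 6 3-(2,6-dibromo-4-methoxyphenoxy)-5-methylphenol
Conditions: Pd(OCOCF3)2 (5 mol %), 2-(dimethylamino)pyridine (10 mol %), TsOH·H2O (20 mol %), O2 (1 atm), DMSO, 80 °C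
Reagents that add atoms: none
Why: Stahl-type aerobic dehydrogenative aromatization, in which a divalent palladium enolate at C6 undergoes β-hydride elimination from C5 and the cross-conjugated dienone tautomerizes to the phenol, creating ring B and erasing the C5 stereocentre, while the aryl bromides survive because no phosphine-ligated zerovalent palladium persists under O2.

**Step 5**
Reactants: 6 3-(2,6-dibromo-4-methoxyphenoxy)-5-methylphenol
Product: 8 [3-bromo-2-(3-hydroxy-5-methylphenoxy)-5-methoxyphenyl]methanol, via aryllithium phenoxide 7 (not isolated)
Conditions: n-BuLi (2.05 equiv), THF, −78 °C; CH2O (g, from cracked paraformaldehyde), −78 °C → rt; then 1 M HCl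
Reagents that add atoms: n-butyllithium ([Li]CCCC); formaldehyde (C=O)
Why: The first equivalent of n-butyllithium deprotonates the phenol and the second performs a single bromine–lithium exchange (together supplying the two lithium atoms of 7), after which 1,2-addition of the aryllithium to formaldehyde gives the benzylic alcohol; the two C–Br bonds are symmetry-equivalent, so one exchange gives one product, and a second exchange is held back by stoichiometry and by the reluctance of an already lithiated ring to carry a second carbanion.

**Step 6**
Reactants: 8 [3-bromo-2-(3-hydroxy-5-methylphenoxy)-5-methoxyphenyl]methanol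
Product: 9 3-(hydroxymethyl)-2-(3-hydroxy-5-methylphenoxy)-5-methoxyphenol
Conditions: Pd2(dba)3 (2 mol %), tBuXPhos (8 mol %), KOH (4 equiv), 1,4-dioxane/H2O (1:1), 100 °C; then 1 M HCl
Reagents that add atoms: potassium hydroxide ([K+].[OH-])
Why: Buchwald-type palladium-catalysed hydroxylation of an aryl bromide, in which the bulky biaryl phosphine drives C–O reductive elimination from the aryl palladium hydroxide and the large excess of hydroxide outcompetes the substrate's own phenoxide and alkoxide.

**Step 7**
Reactants: 9 3-(hydroxymethyl)-2-(3-hydroxy-5-methylphenoxy)-5-methoxyphenol; 10 vinyl palmitate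
Product: 11 betaethrin H, [3-hydroxy-2-(3-hydroxy-5-methylphenoxy)-5-methoxyphenyl]methyl hexadecanoate
Conditions: 10 (3 equiv), immobilized Candida antarctica lipase B (Novozym 435), 4 Å MS, 2-methyl-2-butanol, 45 °C
Reagents that add atoms: none
Why: Lipase-catalysed irreversible transesterification, in which the serine acyl-enzyme transfers the palmitoyl group only to the primary benzylic alcohol (phenols are not substrates) and the vinyl alcohol released tautomerizes to acetaldehyde.

**Compound list**
1 | 4-methoxyphenol | COc1ccc(O)cc1 | starting material
2 | 2,6-dibromo-4-methoxyphenol | COc1cc(Br)c(O)c(Br)c1 | intermediate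
3 | 5-methylcyclohexane-1,3-dione | CC1CC(=O)CC(=O)C1 | starting material
4 | 3-chloro-5-methylcyclohex-2-en-1-one (racemic) | CC1CC(Cl)=CC(=O)C1 | intermediate
5 | 3-(2,6-dibromo-4-methoxyphenoxy)-5-methylcyclohex-2-en-1-one (racemic) | COc1cc(Br)c(OC2=CC(=O)CC(C)C2)c(Br)c1 | intermediate
6 | 3-(2,6-dibromo-4-methoxyphenoxy)-5-methylphenol | COc1cc(Br)c(Oc2cc(C)cc(O)c2)c(Br)c1 | intermediate
7 | lithium 3-(2-bromo-6-lithio-4-methoxyphenoxy)-5-methylphenoxide | [Li]c1cc(OC)cc(Br)c1Oc1cc(C)cc(O[Li])c1 | intermediate
8 | [3-bromo-2-(3-hydroxy-5-methylphenoxy)-5-methoxyphenyl]methanol | OCc1cc(OC)cc(Br)c1Oc1cc(C)cc(O)c1 | intermediate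
9 | 3-(hydroxymethyl)-2-(3-hydroxy-5-methylphenoxy)-5-methoxyphenol | OCc1cc(OC)cc(O)c1Oc1cc(C)cc(O)c1 | intermediate
10 | vinyl palmitate (ethenyl hexadecanoate) | CCCCCCCCCCCCCCCC(=O)OC=C | starting material
11 | betaethrin H | CCCCCCCCCCCCCCCC(=O)OCc1cc(OC)cc(O)c1Oc1cc(C)cc(O)c1 | target

**Totals**
Total step count: 7. Longest linear sequence: 6 steps (1 → 2 → 5 → 6 → 8 → 9 → 11); step 2 is a one-step side branch.

**Three steps most likely to fail**

Step 4 (aerobic aromatization). The vinylogous aryl ester carries a good phenoxide leaving group and may hydrolyse under the acidic conditions, and the catalyst may be sluggish with this enone. The fallback sets out from 5 and comes back at 6. NBS (1.05 equiv, CH2Cl2, 0 °C) brominates the nucleophilic C2 of the vinylogous ester to give 2-bromo-3-(2,6-dibromo-4-methoxyphenoxy)-5-methylcyclohex-2-en-1-one F1. DBU (toluene, rt) then deconjugates the enone and effects 1,4-dehydrobromination, and the dienone tautomerizes to 6. This replaces metal-catalysed oxidation by halogenation and elimination.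

Step 6 (hydroxylation). The free benzylic alcohol can reduce the aryl palladium intermediate by β-hydride elimination, and the ring B phenoxide can compete as a nucleophile. The fallback sets out from 8 and comes back at 9. n-BuLi (3.1 equiv, two for the OH groups and one for bromine–lithium exchange; THF, −78 °C) followed by B(OMe)3 and aqueous work-up gives [3-(hydroxymethyl)-2-(3-hydroxy-5-methylphenoxy)-5-methoxyphenyl]boronic acid F2. H2O2/NaOH (THF/H2O, 0 °C) then oxidizes the C–B bond to give 9. This replaces catalytic C–O coupling by polar borylation and oxidation.

Step 7 (enzymatic acylation). The ortho-aryloxy group may slow or block acceptance of the benzylic alcohol by the lipase. The fallback sets out from 9 and comes back at 11. A Mitsunobu esterification with palmitic acid (CCCCCCCCCCCCCCCC(=O)O; PPh3, DIAD, THF, 0 °C → rt) activates the benzylic alcohol as its oxyphosphonium ion, which the carboxylate displaces with loss of the alcohol oxygen as triphenylphosphine oxide. The far less acidic phenols are not engaged. This reverses the roles (alcohol activated, not the acyl group) and makes no new compound (entry F0).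

**Further compounds**
F1 | step 4 | 2-bromo-3-(2,6-dibromo-4-methoxyphenoxy)-5-methylcyclohex-2-en-1-one (racemic) | COc1cc(Br)c(OC2=C(Br)C(=O)CC(C)C2)c(Br)c1
F2 | step 6 | [3-(hydroxymethyl)-2-(3-hydroxy-5-methylphenoxy)-5-methoxyphenyl]boronic acid | COc1cc(B(O)O)c(Oc2cc(C)cc(O)c2)c(CO)c1
F0 | step 7 | none | none
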